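## Retrosynthetic overview
1. The coumarin lactone ring is closed last. A Knoevenagel condensation and lactonisation joins a salicylaldehyde-type lactol to a dihydropyranone acetic ester, forming C3=C4 and O1–C2.
2. The dihydropyranone ester comes from unmasking and cyclising an eight-carbon chain. That chain is built in one flask: the future ketone carbon C4', as a silyl dithiane (an acyl anion used twice), is bonded first to (R)-propylene oxide and then to methyl 4-bromo-3-methoxycrotonate. This is the key step.
3. The lactol comes from partial reduction of (S)-6,8-dihydroxy-3,5,7-trimethylisochroman-1-one.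
4. The isochromanone comes from a Diels–Alder benzannulation. The diene is a bis(silyloxy)diene from methyl 2-methyl-3-oxopentanoate. The dienophile is the ynoate from lithiated ethyl propiolate and (S)-propylene oxide.
5. Ring order: benzene ring, then the temporary isochromanone ring, with the dihydropyranone ring made in parallel, and the coumarin pyranone ring last.

Assumption: compounds 5, 15 and 17 are bought as catalogue chemicals; primed labels refer to the dihydropyranone ring (O1', C2' bearing CH3, C4' carbonyl, C6' bonded to the coumarin).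

## Route

Step 1
Reactants: 1 ethyl propiolate; 2 (S)-propylene oxide
Product: 4 ethyl (S)-5-hydroxyhex-2-ynoate, via lithium ethyl propiolate 3 (not isolated)
Conditions: 1 (1.5 equiv), n-BuLi (1.5 equiv), THF, −78 °C, 20 min; BF3·OEt2 (1.5 equiv), then 2 (1.0 equiv), −78 °C, 2 h; H2O quench
Reagents that add atoms: none
Why: Yamaguchi–Hirao alkynylation, in which the lithiated propiolate (a donor at the carbon that is normally the Michael-acceptor site of the ynoate) opens the BF3-activated epoxide by SN2 attack at the unhindered CH2, so the C–O stereocentre of 2 is not touched and appears as (S) in 4.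

Step 2
Reactants: 5 methyl 2-methyl-3-oxopentanoate (racemic)
Product: 7 (3Z)-1-methoxy-2-methyl-1,3-bis(trimethylsilyloxy)penta-1,3-diene, via mono silyl enol ether 6 (not isolated)
Conditions: Me3SiOTf (2.4 equiv), Et3N (3 equiv), Et2O, 0 °C to 23 °C, 6 h; pentane extraction, used crude
Reagents that add atoms: trimethylsilyl trifluoromethanesulfonate (Me3SiOTf), SMILES C[Si](C)(C)OS(=O)(=O)C(F)(F)F
Why: Soft-enolisation double O-silylation, in which Me3SiOTf activates each carbonyl while Et3N removes first the acidic C2–H and then the gamma C4–H of 6, giving a Chan-type diene whose equilibrating conditions favour the (3Z) enol silane with the terminal methyl pointing outward in the s-cis form, and no stereocentre is created.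

Step 3
Reactants: 4 ethyl (S)-5-hydroxyhex-2-ynoate; 7 (3Z)-1-methoxy-2-methyl-1,3-bis(trimethylsilyloxy)penta-1,3-diene
Product: 12 (S)-6,8-dihydroxy-3,5,7-trimethylisochroman-1-one, via silylated ynoate 8 (not isolated), via cyclohexadiene cycloadduct 9 (not isolated), via silylated resorcylate 10 (not isolated), via free resorcylate ester 11 (not isolated)
Conditions: Me3SiOC(Me)=NSiMe3 (1.1 equiv), neat, 23 °C, 30 min; 7 (2.5 equiv), neat, sealed tube, 130 °C, 36 h; then TsOH·H2O (0.2 equiv), THF/H2O, 60 °C
Reagents that add atoms: none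
Why: Diels–Alder benzannulation of a Chan/Brassard-type diene with an alkynoate, in which the nucleophilic C4 terminus of 7 bonds to the beta carbon of the ynoate and the ketene-acetal carbon to the alpha carbon, loss of MeOSiMe3 from the ketal carbon aromatises 9 with OH, CH3, OH, CH3 in the required order, and acid then strips silicon and lets the side-chain alcohol lactonise on the flanking ester while the (S) centre remains a spectator.

Step 4
Reactants: 12 (S)-6,8-dihydroxy-3,5,7-trimethylisochroman-1-one
Product: 14 (3S)-3,5,7-trimethylisochromane-1,6,8-triol (lactol as a mixture of C1 epimers), via aluminium lactolate 13 (not isolated)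
Conditions: i-Bu2AlH (3.3 equiv), CH2Cl2, −78 °C, 2 h; 1 M HCl, 0 °C
Reagents that add atoms: none
Why: Partial lactone reduction with i-Bu2AlH, in which two equivalents are taken up as aluminium phenoxides and the third delivers one hydride to give tetrahedral lactolate 13 that is held by chelation to the neighbouring C8 phenoxide and does not collapse at −78 °C, so hydrolysis stops at the lactol, C3 is untouched and the new C1 centre does not matter because it is lost in step 7.

Step 5
Reactants: 15 2-(tert-butyldimethylsilyl)-1,3-dithiane; 16 (R)-propylene oxide; 17 methyl (E)-4-bromo-3-methoxybut-2-enoate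
Product: 21 methyl (E)-4-{2-[(2R)-2-(tert-butyldimethylsilyloxy)propyl]-1,3-dithian-2-yl}-3-methoxybut-2-enoate, via lithiated silyl dithiane 18 (not isolated), via lithium alkoxide adduct 19 (not isolated), via Brook-rearranged dithiane anion 20 (not isolated)
Conditions: t-BuLi (1.05 equiv), Et2O, −78 to −45 °C, 1 h; 16 (1.0 equiv), −78 to −25 °C, 1 h; then 17 (1.2 equiv) in THF/HMPA, −78 °C to 0 °C
Reagents that add atoms: none
Why: Corey–Seebach dithiane umpolung run as a Smith–Tietze anion-relay linchpin coupling, in which masked acyl anion 18 opens epoxide 16 by SN2 attack at its CH2 so the (R) C–O centre is carried over intact, HMPA triggers the 1,4-Brook shift that silylates the new alkoxide and regenerates an acyl anion 20 at the same carbon, and 20 displaces the primary allylic bromide of 17 faster than it can add to the donor-deactivated, fully beta-substituted acrylate, so the future ketone carbon C4' is bonded to two carbons that are themselves electrophiles.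

Step 6
Reactants: 21 methyl (E)-4-{2-[(2R)-2-(tert-butyldimethylsilyloxy)propyl]-1,3-dithian-2-yl}-3-methoxybut-2-enoate
Product: 24 methyl 2-[(2R)-2-methyl-4-oxo-3,4-dihydro-2H-pyran-6-yl]acetate, via silyloxy ketone 22 (not isolated), via hydroxy ketone 23 (not isolated)
Conditions: PhI(OCOCF3)2 (1.3 equiv), MeCN/H2O 9:1, 0 °C, 20 min; then 2 M HCl (cat.), THF, 23 °C, 4 h
Reagents that add atoms: water (H2O), SMILES O
Why: Oxidative dithioacetal hydrolysis with a hypervalent iodine reagent frees the C4' ketone, aqueous acid cleaves the silyl ether, and the liberated alcohol adds to the beta carbon of the methoxyacrylate and expels methanol (6-exo oxa-Michael addition–elimination) with the double bond settling in conjugation with the ketone as the more stable vinylogous ester, the C–O bond of the stereocentre never being broken so (R) is retained.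

Step 7
Reactants: 14 (3S)-3,5,7-trimethylisochromane-1,6,8-triol; 24 methyl 2-[(2R)-2-methyl-4-oxo-3,4-dihydro-2H-pyran-6-yl]acetate
Product: 27 7-hydroxy-5-[(2S)-2-hydroxypropyl]-6,8-dimethyl-3-[(2R)-2-methyl-4-oxo-3,4-dihydro-2H-pyran-6-yl]-2H-chromen-2-one (target), via open hydroxy aldehyde 25 (not isolated), via Knoevenagel adduct 26 (not isolated)
Conditions: piperidine (0.2 equiv), AcOH (0.2 equiv), MeCN, 4 Å molecular sieves, 45 °C, 12 h
Reagents that add atoms: none
Why: Knoevenagel condensation followed by transesterification (the classical salicylaldehyde route to 3-substituted coumarins), in which lactol 14 opens to 25, its piperidine iminium is attacked by the doubly activated CH2 of 24 (alpha to the ester and vinylogously alpha to the ketone), the reversible alkene geometry is drained through Z isomer 26 by irreversible lactonisation of the ortho phenol, and the buffered mild conditions avoid retro-oxa-Michael opening of the pyranone so both stereocentres persist.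

## Compound list
1 | ethyl propiolate | C#CC(=O)OCC | starting material
2 | (S)-propylene oxide | C[C@H]1CO1 | starting material
3 | lithium ethyl propiolate | [Li]C#CC(=O)OCC | intermediate (not isolated)
4 | ethyl (S)-5-hydroxyhex-2-ynoate | CCOC(=O)C#CC[C@H](C)O | intermediate
5 | methyl 2-methyl-3-oxopentanoate (racemic) | CCC(=O)C(C)C(=O)OC | starting material
6 | methyl 2-methyl-3-(trimethylsilyloxy)pent-2-enoate | CCC(O[Si](C)(C)C)=C(C)C(=O)OC | intermediate (not isolated)
7 | (3Z)-1-methoxy-2-methyl-1,3-bis(trimethylsilyloxy)penta-1,3-diene (C1=C2 geometry mixed) | COC(O[Si](C)(C)C)=C(C)/C(O[Si](C)(C)C)=C/C | intermediate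
8 | ethyl (S)-5-(trimethylsilyloxy)hex-2-ynoate | CCOC(=O)C#CC[C@H](C)O[Si](C)(C)C | intermediate (not isolated)
9 | cyclohexa-1,4-diene cycloadduct of 7 and 8 (ring sp3 centres undefined) | CCOC(=O)C1=C(C[C@H](C)O[Si](C)(C)C)C(C)C(O[Si](C)(C)C)=C(C)C1(OC)O[Si](C)(C)C | intermediate (not isolated)
10 | ethyl 2-hydroxy-3,5-dimethyl-4-(trimethylsilyloxy)-6-[(2S)-2-(trimethylsilyloxy)propyl]benzoate | CCOC(=O)c1c(O)c(C)c(O[Si](C)(C)C)c(C)c1C[C@H](C)O[Si](C)(C)C | intermediate (not isolated)
11 | ethyl 2,4-dihydroxy-6-[(2S)-2-hydroxypropyl]-3,5-dimethylbenzoate | CCOC(=O)c1c(O)c(C)c(O)c(C)c1C[C@H](C)O | intermediate (not isolated)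
12 | (S)-6,8-dihydroxy-3,5,7-trimethylisochroman-1-one | C[C@H]1Cc2c(C)c(O)c(C)c(O)c2C(=O)O1 | intermediate
13 | tris(diisobutylaluminium) derivative of lactol 14 | C[C@H]1Cc2c(C)c(O[Al](CC(C)C)CC(C)C)c(C)c(O[Al](CC(C)C)CC(C)C)c2C(O[Al](CC(C)C)CC(C)C)O1 | intermediate (not isolated)
14 | (3S)-3,5,7-trimethylisochromane-1,6,8-triol (C1 epimers) | C[C@H]1Cc2c(C)c(O)c(C)c(O)c2C(O)O1 | intermediate
15 | 2-(tert-butyldimethylsilyl)-1,3-dithiane | CC(C)(C)[Si](C)(C)C1SCCCS1 | starting material
16 | (R)-propylene oxide | C[C@@H]1CO1 | starting material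
17 | methyl (E)-4-bromo-3-methoxybut-2-enoate | COC(=O)/C=C(/OC)CBr | starting material
18 | 2-lithio-2-(tert-butyldimethylsilyl)-1,3-dithiane | [Li]C1([Si](C)(C)C(C)(C)C)SCCCS1 | intermediate (not isolated)
19 | lithium (R)-1-[2-(tert-butyldimethylsilyl)-1,3-dithian-2-yl]propan-2-olate | C[C@@H](O[Li])CC1([Si](C)(C)C(C)(C)C)SCCCS1 | intermediate (not isolated)
20 | 2-lithio-2-[(2R)-2-(tert-butyldimethylsilyloxy)propyl]-1,3-dithiane | [Li]C1(C[C@@H](C)O[Si](C)(C)C(C)(C)C)SCCCS1 | intermediate (not isolated)
21 | methyl (E)-4-{2-[(2R)-2-(tert-butyldimethylsilyloxy)propyl]-1,3-dithian-2-yl}-3-methoxybut-2-enoate | COC(=O)/C=C(/OC)CC1(C[C@@H](C)O[Si](C)(C)C(C)(C)C)SCCCS1 | intermediate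
22 | methyl (R,E)-7-(tert-butyldimethylsilyloxy)-3-methoxy-5-oxooct-2-enoate | COC(=O)/C=C(/OC)CC(=O)C[C@@H](C)O[Si](C)(C)C(C)(C)C | intermediate (not isolated)
23 | methyl (R,E)-7-hydroxy-3-methoxy-5-oxooct-2-enoate | COC(=O)/C=C(/OC)CC(=O)C[C@@H](C)O | intermediate (not isolated)
24 | methyl 2-[(2R)-2-methyl-4-oxo-3,4-dihydro-2H-pyran-6-yl]acetate | COC(=O)CC1=CC(=O)C[C@@H](C)O1 | intermediate
25 | 2,4-dihydroxy-6-[(2S)-2-hydroxypropyl]-3,5-dimethylbenzaldehyde | C[C@H](O)Cc1c(C)c(O)c(C)c(O)c1C=O | intermediate (not isolated)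
26 | methyl (Z)-3-{2,4-dihydroxy-6-[(2S)-2-hydroxypropyl]-3,5-dimethylphenyl}-2-[(2R)-2-methyl-4-oxo-3,4-dihydro-2H-pyran-6-yl]acrylate | COC(=O)/C(C1=CC(=O)C[C@@H](C)O1)=C\c1c(O)c(C)c(O)c(C)c1C[C@H](C)O | intermediate (not isolated)
27 | 7-hydroxy-5-[(2S)-2-hydroxypropyl]-6,8-dimethyl-3-[(2R)-2-methyl-4-oxo-3,4-dihydro-2H-pyran-6-yl]-2H-chromen-2-one | Cc1c(O)c(C)c2oc(=O)c(C3=CC(=O)C[C@@H](C)O3)cc2c1C[C@H](C)O | target

## Step count and risks
Total step count: 7. Longest linear sequence: 4 steps (steps 1, 3, 4 and 7, or equally steps 2, 3, 4 and 7).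

**Most likely to fail, first: step 5.** Anion 20 may deprotonate the CH2Br of 17 or attack its acrylate instead of displacing bromide. The fallback gives up the dithiane linchpin and brings in the ketone carbon as an acetylide carbon. It sets out from 1 and 16, comes back at 24, and replaces steps 5 and 6.
- Lithiated 1 (that is 3; n-BuLi, BF3·OEt2, THF, −78 °C) opens 16 to give ethyl (R)-5-hydroxyhex-2-ynoate F1.
- Claisen condensation of F1 with LiCH2CO2Me (3.5 equiv, from methyl acetate and LiN(iPr)2, THF, −78 °C) gives methyl (R)-7-hydroxy-3-oxooct-4-ynoate F2.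
- Et2NH adds to the ynone to give methyl (R,E)-5-(diethylamino)-7-hydroxy-3-oxooct-4-enoate F3.
- 1 M HCl in THF hydrolyses the enaminone and closes the hydroxy diketone to 24.

**Second: step 3.** The open-chain tetrasubstituted diene 7 may be too hindered to build a hexasubstituted ring with an internal ynoate. The fallback replaces it with an Alder–Rickert sequence using a ring-locked s-cis diene. It sets out from 8 (made from 4 as in step 3) and comes back at 11, which lactonises to 12 as before.
- Commercial 2-methylcyclohexane-1,3-dione is methylated through its dianion (LiN(iPr)2 2.2 equiv, THF/HMPA, then MeI) to give 2,4-dimethylcyclohexane-1,3-dione F4.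
- Equilibrating double O-silylation (Me3SiOTf, Et3N) gives the more substituted 2,4-dimethyl-1,3-bis(trimethylsilyloxy)cyclohexa-1,3-diene F5.
- Heating F5 with 8 (neat, 170 °C) gives ethyl 4,6-dimethyl-1,5-bis(trimethylsilyloxy)-3-[(2S)-2-(trimethylsilyloxy)propyl]bicyclo[2.2.2]octa-2,5-diene-2-carboxylate F6.
- F6 loses ethene by cycloreversion to give ethyl 3,5-dimethyl-2,4-bis(trimethylsilyloxy)-6-[(2S)-2-(trimethylsilyloxy)propyl]benzoate F7.
- The acid work-up of step 3 converts F7 to 11.

**Third: step 4.** The electron-rich, chelated lactone may not react at −78 °C, or may over-reduce when warmed. The fallback replaces the partial reduction by a full reduction and selective re-oxidation. It sets out from 12 and comes back at 14.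
- LiAlH4 (THF, 0 °C to 23 °C) gives 4-(hydroxymethyl)-5-[(2S)-2-hydroxypropyl]-2,6-dimethylbenzene-1,3-diol F8.
- Crude F8 is oxidised only at the benzylic alcohol with MnO2 (CH2Cl2/acetone, 23 °C) to give 25, which closes to 14.

Further compounds
F1 | step 5 | ethyl (R)-5-hydroxyhex-2-ynoate | CCOC(=O)C#CC[C@@H](C)O
F2 | step 5 | methyl (R)-7-hydroxy-3-oxooct-4-ynoate | COC(=O)CC(=O)C#CC[C@@H](C)O
F3 | step 5 | methyl (R,E)-5-(diethylamino)-7-hydroxy-3-oxooct-4-enoate | CCN(CC)/C(C[C@@H](C)O)=C/C(=O)CC(=O)OC
F4 | step 3 | 2,4-dimethylcyclohexane-1,3-dione | CC1CCC(=O)C(C)C1=O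
F5 | step 3 | 2,4-dimethyl-1,3-bis(trimethylsilyloxy)cyclohexa-1,3-diene | CC1=C(O[Si](C)(C)C)C(C)=C(O[Si](C)(C)C)CC1
F6 | step 3 | ethyl 4,6-dimethyl-1,5-bis(trimethylsilyloxy)-3-[(2S)-2-(trimethylsilyloxy)propyl]bicyclo[2.2.2]octa-2,5-diene-2-carboxylate | CCOC(=O)C1=C(C[C@H](C)O[Si](C)(C)C)C2(C)CCC1(O[Si](C)(C)C)C(C)=C2O[Si](C)(C)C
F7 | step 3 | ethyl 3,5-dimethyl-2,4-bis(trimethylsilyloxy)-6-[(2S)-2-(trimethylsilyloxy)propyl]benzoate | CCOC(=O)c1c(O[Si](C)(C)C)c(C)c(O[Si](C)(C)C)c(C)c1C[C@H](C)O[Si](C)(C)C
F8 | step 4 | 4-(hydroxymethyl)-5-[(2S)-2-hydroxypropyl]-2,6-dimethylbenzene-1,3-diol | C[C@H](O)Cc1c(C)c(O)c(C)c(O)c1CO
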